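The earlier runs and the new flask were generated by integration with constants of no real substance; the scatter is artificial.

A small charge of solid substrate, in red, turns more of itself into target by 5.00 h than the large charge of amber at the same reagent.

| setting | red | amber | teal | flask |
|---|---|---|---|---|
| solid substrate | 0.15 M | 0.35 M | 0.23 M | 0.23 M |
| reagent | 0.46 M | 0.46 M | 0.92 M | 0.460 M |
| remark | run made earlier | run made earlier | run made earlier |  |
| time |  |  |  | 5.0 h |

| run | time / h | target / % | solid product / % |
|---|---|---|---|
| red | 0.250 | 1.0 | 0 |
| red | 0.833 | 4.0 | 0 |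
| red | 1.33 | 6.0 | 0 |
| red | 2.00 | 7.8 | 0 |
| red | 3.00 | 11.9 | 0 |
| red | 4.00 | 15.0 | 0 |
| red | 5.00 | 17.8 | 0.3 |
| amber | 0.667 | 0.9 | 0.2 |
| amber | 1.33 | 1.4 | 0.3 |
| amber | 2.00 | 0.6 | 0 |
| amber | 3.00 | 0.7 | 0 |
| amber | 4.00 | 0.7 | 0 |
| amber | 5.00 | 1.0 | 0 |
| teal | 0.417 | 2.5 | 0.1 |
| teal | 0.833 | 4.8 | 0 |
| teal | 1.33 | 5.5 | 0 |
| teal | 2.50 | 6.4 | 0 |
| teal | 5.00 | 16.3 | 1.5 |

(scatter of a reading: 0.3 percentage points)

- for target the solid product and idle adduct are counted in
- as a solid, counted per litre of solution: solid substrate, solid product
- at the start none of the solid substrate is in solution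
- dissolved substrate means what is dissolved; the solid is not counted in it

- the target and solid product and idle adduct together standing at 5.0 h, as a percentage of the solid substrate charged
- concentration of dissolved substrate in solution at 5.0 h, in percent of saturation

1. Red, with 0.15 M of solid substrate, rises steadily at 0.0347 h⁻¹ as a fraction of the charge, which looks close to zero order, and reaches 17.8% at 5.00 h. Amber, at the same reagent, is charged with 0.35 M of solid and reads 1.0% at 5.00 h.

2. Call the toll of the charge the natural logarithm of that drop in the end fraction per molar of solid added, reagent and time held: 14.4 M⁻¹, a reading that carries the scatter of amber's small end value.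

3. Now draw your flask. Teal has the same solid and twice the reagent, and it starts at 0.0576 h⁻¹. If target grows in proportion to reagent, the flask starts at 0.0288 h⁻¹.

4. Teal bends after 0.833 h. With the same knee, I expect the flask to level near 2.40% and to stay close to that up to about 2.50 h, where teal reads 6.4% before rising again.

5. The toll, counted from red, gives my estimate for the end, 5.63%, so I draw the last stretch climbing at 0.0129 h⁻¹. No reading shows dissolved substrate, so I put no number on saturation.

6. The forecast gives 6% and 96%, and says of the flask: “It should fall between amber and red and is probably still in or just leaving a stall”.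

7. The flask gives 6.91%, with dissolved substrate at 56.9% of saturation.

    solid substrate ⇌ dissolved substrate, rate k1*(cs1 - [dissolved substrate]) while solid is left; crystals form when [dissolved substrate] > cs1 (solubility = 0.150 M, k = 0.670 h⁻¹)
    dissolved substrate + reagent → target (k = 1.40 M⁻¹ h⁻¹)
    2 dissolved substrate → side product A (k = 1.10 M⁻¹ h⁻¹)
    solid product ⇌ target, rate k4*(cs4 - [target]) while solid is left; crystals form when [target] > cs4 (solubility = 28.0 mM, k = 87.0 h⁻¹)
    reagent + target ⇌ idle adduct, settled at all times (K = 2.10 M⁻¹)
    solid substrate + target → side product B (k = 17.0 M⁻¹ h⁻¹)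
    reagent ⇌ dormant form (K = 7.80, k = 1.30 h⁻¹)

Of the settings tried on this flask, each moved alone by the same factor, the order of greatest effect on the first asked percentage is solid substrate (6.4 points), then time (2.9 points), then reagent (2.8 points). From red to this flask the toll reads 11.8 M⁻¹, against my 14.4 M⁻¹. Carried from this flask to a neighbour charged with 0.92 M of solid substrate at the same reagent, the toll of 14.4 M⁻¹ gives <0.001%, and the neighbour stands at 0.0681%.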